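**Retrosynthetic overview**

1. Target 24 is the caffeate ester of (−)-lariciresinol; the ester C–O bond is made last, from the primary alcohol 19 and the silylated acid 22.
2. Structural feature: if the benzylic CH2 carbon on oxolane C4 is bonded back to the oxygen of the C3 CH2O group, a second oxolane closes. The result is the C2-symmetric 2,6-diaryl-3,7-dioxabicyclo[3.3.0]octane of (−)-pinoresinol (18), in which the oxolane C2–aryl bond and the benzylic CH2–aryl bond are symmetry-equivalent.
3. Both aryl–carbon bonds are therefore cut together: bis-lactol diacetate 10 (a double oxocarbenium precursor) plus two aryl groups from Grignard reagent 13 via zinc.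
4. 10 comes from the (1S,5S) bis-lactone 8, whose two stereocentres are set by two Evans benzyloxymethylations of the succinyl bis-imide 3.
5. Ring order: both oxolane (lactone) rings form together in step 4, before any aryl group is present; one of them is re-opened by hydrogenolysis in step 9 (either one, by symmetry).

Key step: step 8

Assumption: diacetate 10 is expected as a mixture of anomers at its two acetal carbons and is used as such, because both carbons become planar in step 8; the exo,exo anomer is drawn in the list.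

**Step 1**
Reactants: 1 succinyl chloride; 2 (R)-4-benzyl-1,3-oxazolidin-2-one (2 equiv)
Product: 3 1,4-bis[(4R)-4-benzyl-2-oxo-1,3-oxazolidin-3-yl]butane-1,4-dione
Conditions: n-BuLi (2.05 equiv), THF, −78 °C; then 1, −78 to 0 °C
Reagents that add atoms: none
Why: N-acylation of the lithiated oxazolidinone by both acid chloride groups is the standard attachment of an Evans auxiliary and creates no stereocentre.

**Step 2**
Reactants: 3 succinyl bis-imide; 4 benzyl chloromethyl ether (2 equiv)
Product: 5 (2S)-2-(benzyloxymethyl)-1,4-bis[(4R)-4-benzyl-2-oxo-1,3-oxazolidin-3-yl]butane-1,4-dione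
Conditions: TiCl4 (1.1 equiv), iPr2NEt (1.15 equiv), CH2Cl2, 0 °C; then 4, 0 °C
Reagents that add atoms: none
Why: Soft enolisation gives the chelated Z titanium enolate of one imide, and the Evans alkylation with 4 takes place on the face opposite the C4 benzyl group of the (R)-auxiliary, which sets the new α-centre as S.

**Step 3**
Reactants: 5 mono-benzyloxymethyl bis-imide; 4 benzyl chloromethyl ether (2 equiv)
Product: 6 (2S,3S)-2,3-bis(benzyloxymethyl)-1,4-bis[(4R)-4-benzyl-2-oxo-1,3-oxazolidin-3-yl]butane-1,4-dione
Conditions: TiCl4 (1.1 equiv), iPr2NEt (1.15 equiv), CH2Cl2, 0 °C; then 4, 0 °C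
Reagents that add atoms: none
Why: In this second Evans titanium-enolate alkylation, enolisation should occur only at the remaining CH2 (the substituted α-carbon resists enolisation through allylic strain) and the second (R)-auxiliary again directs 4 anti to its benzyl group, giving the C2-symmetric (2S,3S) product.

**Step 4**
Reactants: 6 bis(benzyloxymethyl) bis-imide
Product: 8 (1S,5S)-3,7-dioxabicyclo[3.3.0]octane-2,6-dione, via bis(hydroxymethyl) bis-imide 7 (not isolated)
Conditions: H2 (1 atm), 10% Pd/C, EtOAc–EtOH, rt; then TsOH·H2O (cat.), CH2Cl2, rt to 40 °C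
Reagents that add atoms: none
Why: Hydrogenolysis of the two benzyl ethers frees two primary alcohols, each of which attacks the imide carbonyl on the neighbouring carbon in a five-membered lactonisation (intramolecular transacylation) that expels the auxiliary, and the (2S,3S) configuration allows only the cis-fused bis-lactone.

**Step 5**
Reactants: 8 bis-lactone
Product: 10 (1S,5S)-2,6-diacetoxy-3,7-dioxabicyclo[3.3.0]octane, via bis-aluminium hemiacetal 9 (not isolated)
Conditions: iBu2AlH (2.2 equiv), CH2Cl2, −78 °C; then pyridine, DMAP, Ac2O, −78 to 0 °C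
Reagents that add atoms: acetic anhydride, CC(=O)OC(C)=O
Why: Low-temperature iBu2AlH reduction of each γ-lactone stops at the aluminium hemiacetal, which is acylated in the same flask (reductive acetylation of a lactone), so the water-soluble bis-lactol is never isolated and the bridgehead centres are untouched.

**Step 6**
Reactants: 11 4-bromo-2-methoxyphenol
Product: 12 tert-butyl(4-bromo-2-methoxyphenoxy)dimethylsilane
Conditions: TBSCl, imidazole, DMF, rt
Reagents that add atoms: tert-butyldimethylsilyl chloride, CC(C)(C)[Si](C)(C)Cl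
Why: Standard silylation of a phenol masks the acidic OH before the organometallic steps.

**Step 7**
Reactants: 12 silylated aryl bromide
Product: 13 [4-(tert-butyldimethylsilyloxy)-3-methoxyphenyl]magnesium bromide (THF solution, titrated and used directly)
Conditions: Mg turnings, I2 (cat.), THF, 40–60 °C
Reagents that add atoms: magnesium, [Mg]
Why: Direct magnesium insertion into the aryl bromide (Grignard reagent formation) tolerates the aryl silyl ether and the methoxy group.

**Step 8**
Reactants: 10 bis-lactol diacetate; 13 aryl Grignard reagent (5 equiv)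
Product: 18 bis-TBS (−)-pinoresinol [(1S,2R,5S,6R)-2,6-diaryl-3,7-dioxabicyclo[3.3.0]octane; aryl = 4-(tert-butyldimethylsilyloxy)-3-methoxyphenyl; both aryl groups exo], via diarylzinc 14 (not isolated), via first oxocarbenium ion 15 (not isolated), via monoaryl acetate 16 (not isolated), via second oxocarbenium ion 17 (not isolated)
Conditions: 13, ZnBr2 (2.5 equiv), THF, 0 °C to rt; then 10, BF3·OEt2 (3 equiv), toluene–THF, −30 °C to rt
Reagents that add atoms: none
Why: BF3·OEt2, helped by the ZnBr2 and MgBr2 present, removes one anomeric acetate of 10 to give the cis-fused bicyclic oxocarbenium ion 15; the C–Zn bond of 14 delivers its ipso carbon to the cationic carbon to give 16, and the same ionisation–arylation through 17 at the second acetal gives 18. The closest known reaction type is the Lewis-acid-promoted substitution of α-acetoxy ethers, anomeric sulfones and glycosyl halides by organozinc reagents made from Grignard reagents and ZnBr2, as used for C-aryl glycosides and 2-aryl oxolanes. No ring is closed: both oxolane rings are already present in 10 and only the two acetal-carbon–aryl bonds are formed. Each new benzylic stereocentre is set by approach of the arylzinc to the convex (exo) face of the cis-fused oxocarbenium ion, anti to the other ring; with the (1S,5S) bridgeheads fixed, this gives the (2R,6R) centres of the (−)-series. The step needs exo selectivity twice, arylation only at the metal-bearing carbon (no Friedel–Crafts attack at other ring positions) and complete reaction of both acetals; the folded bicycle, the defined C–Zn bond and the excess of 14 should secure these.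

**Step 9**
Reactants: 18 bis-TBS (−)-pinoresinol
Product: 19 bis-TBS (−)-lariciresinol {[(2R,3S,4S)-2-aryl-4-(arylmethyl)oxolan-3-yl]methanol; aryl = 4-(tert-butyldimethylsilyloxy)-3-methoxyphenyl}
Conditions: H2 (1 atm), 10% Pd/C, EtOAc, rt, stopped after uptake of one equivalent
Reagents that add atoms: none
Why: Catalytic hydrogenolysis of one benzylic C–O bond is made easy by the para-oxygenated aryl group, the two such bonds are equivalent through the C2 axis so either cleavage gives 19, and the cleaved carbon becomes CH2 while the three remaining stereocentres are untouched.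

**Step 10**
Reactants: 20 caffeic acid
Product: 22 (E)-3-[3,4-bis(tert-butyldimethylsilyloxy)phenyl]prop-2-enoic acid, via tris-silyl caffeate 21 (not isolated)
Conditions: TBSCl (3.5 equiv), imidazole, DMF, rt; then AcOH–THF–H2O, rt
Reagents that add atoms: tert-butyldimethylsilyl chloride, CC(C)(C)[Si](C)(C)Cl
Why: Exhaustive silylation followed by selective hydrolysis of the much more labile silyl ester leaves the two aryl silyl ethers and the free acid, with the E alkene unchanged.

**Step 11**
Reactants: 19 bis-TBS (−)-lariciresinol; 22 bis-TBS caffeic acid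
Product: 23 tetrakis-TBS (−)-lariciresinol caffeate {[(2R,3S,4S)-2-aryl-4-(arylmethyl)oxolan-3-yl]methyl (E)-3-[3,4-bis(tert-butyldimethylsilyloxy)phenyl]prop-2-enoate}
Conditions: DCC, DMAP (cat.), CH2Cl2, 0 °C to rt
Reagents that add atoms: none
Why: Steglich esterification (carbodiimide activation with DMAP acyl transfer) joins the only free hydroxyl of 19 to acid 22, and no stereocentre is involved.

**Step 12**
Reactants: 23 tetrakis-TBS ester
Product: 24 [(2R,3S,4S)-2-(4-hydroxy-3-methoxyphenyl)-4-[(4-hydroxy-3-methoxyphenyl)methyl]oxolan-3-yl]methyl (E)-3-(3,4-dihydroxyphenyl)prop-2-enoate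
Conditions: Bu4NF (4.5 equiv), AcOH (5 equiv), THF, 0 °C
Reagents that add atoms: none
Why: Fluoride cleavage of the four aryl silyl ethers, buffered with AcOH so that each phenoxide is protonated at once, should leave the cinnamate ester, the E alkene and the benzylic oxolane ether intact and give the target.

**Compound list**

1 | succinyl chloride | O=C(Cl)CCC(Cl)=O | starting material
2 | (R)-4-benzyl-1,3-oxazolidin-2-one | O=C1N[C@H](Cc2ccccc2)CO1 | starting material
3 | 1,4-bis[(4R)-4-benzyl-2-oxo-1,3-oxazolidin-3-yl]butane-1,4-dione | O=C(CCC(=O)N1[C@H](Cc2ccccc2)COC1=O)N1[C@H](Cc2ccccc2)COC1=O | intermediate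
4 | benzyl chloromethyl ether | ClCOCc1ccccc1 | starting material
5 | (2S)-2-(benzyloxymethyl)-1,4-bis[(4R)-4-benzyl-2-oxo-1,3-oxazolidin-3-yl]butane-1,4-dione | O=C(C[C@@H](COCc1ccccc1)C(=O)N1[C@H](Cc2ccccc2)COC1=O)N1[C@H](Cc2ccccc2)COC1=O | intermediate
6 | (2S,3S)-2,3-bis(benzyloxymethyl)-1,4-bis[(4R)-4-benzyl-2-oxo-1,3-oxazolidin-3-yl]butane-1,4-dione | O=C([C@H](COCc1ccccc1)[C@@H](COCc1ccccc1)C(=O)N1[C@H](Cc2ccccc2)COC1=O)N1[C@H](Cc2ccccc2)COC1=O | intermediate
7 | (2S,3S)-2,3-bis(hydroxymethyl)-1,4-bis[(4R)-4-benzyl-2-oxo-1,3-oxazolidin-3-yl]butane-1,4-dione (not isolated) | O=C([C@H](CO)[C@@H](CO)C(=O)N1[C@H](Cc2ccccc2)COC1=O)N1[C@H](Cc2ccccc2)COC1=O | intermediate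
8 | (1S,5S)-3,7-dioxabicyclo[3.3.0]octane-2,6-dione (cis-fused C2-symmetric bis-lactone) | O=C1[C@@H]2COC(=O)[C@@H]2CO1 | intermediate
9 | (1S,5S)-2,6-bis(diisobutylaluminoxy)-3,7-dioxabicyclo[3.3.0]octane (not isolated; acetal carbons undefined) | CC(C)C[Al](CC(C)C)OC1[C@@H]2COC(O[Al](CC(C)C)CC(C)C)[C@@H]2CO1 | intermediate
10 | (1S,5S)-2,6-diacetoxy-3,7-dioxabicyclo[3.3.0]octane (anomer mixture; exo,exo anomer drawn) | CC(=O)O[C@H]1[C@@H]2CO[C@@H](OC(C)=O)[C@@H]2CO1 | intermediate
11 | 4-bromo-2-methoxyphenol | COc1cc(Br)ccc1O | starting material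
12 | tert-butyl(4-bromo-2-methoxyphenoxy)dimethylsilane | COc1cc(Br)ccc1O[Si](C)(C)C(C)(C)C | intermediate
13 | [4-(tert-butyldimethylsilyloxy)-3-methoxyphenyl]magnesium bromide | COc1cc([Mg]Br)ccc1O[Si](C)(C)C(C)(C)C | intermediate
14 | bis[4-(tert-butyldimethylsilyloxy)-3-methoxyphenyl]zinc (not isolated) | COc1cc([Zn]c2ccc(O[Si](C)(C)C(C)(C)C)c(OC)c2)ccc1O[Si](C)(C)C(C)(C)C | intermediate
15 | monoacetate oxocarbenium ion of the (1S,5S) bicycle, C=O+ in one ring (not isolated) | CC(=O)O[C@H]1[C@@H]2C[O+]=C[C@@H]2CO1 | intermediate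
16 | (1S,5S,6R)-2-acetoxy-6-[4-(tert-butyldimethylsilyloxy)-3-methoxyphenyl]-3,7-dioxabicyclo[3.3.0]octane, aryl exo (not isolated) | CC(=O)O[C@H]1[C@@H]2CO[C@@H](c3ccc(O[Si](C)(C)C(C)(C)C)c(OC)c3)[C@@H]2CO1 | intermediate
17 | exo-monoaryl oxocarbenium ion of the (1S,5S) bicycle (not isolated) | [O+]1=C[C@@H]2CO[C@@H](c3ccc(O[Si](C)(C)C(C)(C)C)c(OC)c3)[C@@H]2C1 | intermediate
18 | bis-TBS (−)-pinoresinol, (1S,2R,5S,6R)-2,6-bis[4-(tert-butyldimethylsilyloxy)-3-methoxyphenyl]-3,7-dioxabicyclo[3.3.0]octane | COc1cc([C@H]2[C@@H]3CO[C@@H](c4ccc(O[Si](C)(C)C(C)(C)C)c(OC)c4)[C@@H]3CO2)ccc1O[Si](C)(C)C(C)(C)C | intermediate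
19 | bis-TBS (−)-lariciresinol, [(2R,3S,4S)-2-[4-(tert-butyldimethylsilyloxy)-3-methoxyphenyl]-4-[[4-(tert-butyldimethylsilyloxy)-3-methoxyphenyl]methyl]oxolan-3-yl]methanol | COc1cc(C[C@@H]2CO[C@@H](c3ccc(O[Si](C)(C)C(C)(C)C)c(OC)c3)[C@@H]2CO)ccc1O[Si](C)(C)C(C)(C)C | intermediate
20 | caffeic acid | OC(=O)/C=C/c1ccc(O)c(O)c1 | starting material
21 | tert-butyldimethylsilyl (E)-3-[3,4-bis(tert-butyldimethylsilyloxy)phenyl]prop-2-enoate (not isolated) | CC(C)(C)[Si](C)(C)OC(=O)/C=C/c1ccc(O[Si](C)(C)C(C)(C)C)c(O[Si](C)(C)C(C)(C)C)c1 | intermediate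
22 | (E)-3-[3,4-bis(tert-butyldimethylsilyloxy)phenyl]prop-2-enoic acid | OC(=O)/C=C/c1ccc(O[Si](C)(C)C(C)(C)C)c(O[Si](C)(C)C(C)(C)C)c1 | intermediate
23 | tetrakis-TBS (−)-lariciresinol caffeate | COc1cc(C[C@@H]2CO[C@@H](c3ccc(O[Si](C)(C)C(C)(C)C)c(OC)c3)[C@@H]2COC(=O)/C=C/c2ccc(O[Si](C)(C)C(C)(C)C)c(O[Si](C)(C)C(C)(C)C)c2)ccc1O[Si](C)(C)C(C)(C)C | intermediate
24 | [(2R,3S,4S)-2-(4-hydroxy-3-methoxyphenyl)-4-[(4-hydroxy-3-methoxyphenyl)methyl]oxolan-3-yl]methyl (E)-3-(3,4-dihydroxyphenyl)prop-2-enoate | COc1cc(C[C@@H]2CO[C@@H](c3ccc(O)c(OC)c3)[C@@H]2COC(=O)/C=C/c2ccc(O)c(O)c2)ccc1O | target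

**Step count**

Total: 12 steps. Longest linear sequence: 9 steps (1, 2, 3, 4, 5, 8, 9, 11, 12).

**Steps most likely to fail**

Step 8 (two-directional arylation). What may go wrong:
- proton loss from the bicyclic oxocarbenium ions to give enol ethers;
- sluggish ionisation of the second acetal;
- Lewis-acid re-opening of the new electron-rich benzylic ethers, with epimerisation to endo-aryl isomers or oligomerisation;
- transfer of aryl from zinc to boron.

The fallback sets out from 8 and 12 and returns at 18. Bromine–lithium exchange on 12 (n-BuLi, THF, −78 °C) gives [4-(tert-butyldimethylsilyloxy)-3-methoxyphenyl]lithium F1. Added to bis-lactone 8 at −78 °C (2.2 equiv, premixed with anhydrous CeCl3 to suppress enolisation), it should stop at the ketone stage and give, after work-up, (2S,3S)-1,4-diaryl-2,3-bis(hydroxymethyl)butane-1,4-dione F2. NaBH4 in MeOH at 0 °C reduces this to (2S,3S)-1,4-diaryl-2,3-bis(hydroxymethyl)butane-1,4-diol F3, with the carbinol configuration uncontrolled. Camphorsulfonic acid in CH2Cl2 then closes both oxolane rings: each para-oxygen-stabilised benzylic cation is captured by the primary hydroxyl on the far carbon. This cyclodehydration is reversible and stereoconvergent and should favour the exo,exo-diaryl furofuran 18 whatever the carbinol configuration.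

Step 3 (second benzyloxymethylation). What may go wrong:
- enolisation at the wrong α-carbon;
- mismatched double stereodifferentiation between the first α-centre and the second auxiliary, leading towards the meso-type diastereomer;
- slow enolisation because the ether and both imides compete for TiCl4.

The fallback sets out from 1 and 4 and returns at 8; it trades auxiliary control for a classical resolution. Compound 1 is esterified with tert-butanol (pyridine, Et2O) to di-tert-butyl succinate F4. Its vicinal dianion (LiN(iPr)2, 2.2 equiv, THF, −78 °C) is alkylated twice with 4 to give di-tert-butyl 2,3-bis(benzyloxymethyl)succinate F5, as the racemic C2 diastereomer mixed with the meso form. CF3CO2H in CH2Cl2 removes the tert-butyl groups to give 2,3-bis(benzyloxymethyl)succinic acid F6. Fractional crystallisation of its salt with an enantiopure amine (for example quinine or (S)-1-phenylethylamine) is used to obtain (2S,3S)-2,3-bis(benzyloxymethyl)succinic acid F7. Its configuration would be assigned by carrying a sample on to 18 and comparing the sign of rotation with that of pinoresinol. Hydrogenolysis of F7 (H2, Pd/C, EtOAc–EtOH) followed by TsOH gives 8; any meso material cannot close the second ring, ends as a monolactone acid and is removed by bicarbonate extraction.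

Step 9 (single hydrogenolysis). What may go wrong:
- cleavage of the second benzylic ether before the first is complete (over-reduction to the ring-opened diol);
- slow loss of aryl silyl groups on the catalyst.

The fallback sets out from 18 and returns at 19. Compound 18 is hydrogenolysed exhaustively (H2, Pd(OH)2/C, EtOAc–AcOH) to bis-TBS (2S,3S)-secoisolariciresinol F8. One benzylic position of this C2-symmetric diol is then oxidised with DDQ (1.1 equiv, CH2Cl2, 0 °C). The resulting benzylic cation is trapped by the hydroxymethyl group on the far carbon to re-form a single oxolane, with the aryl group trans to the neighbouring CH2OH group, which is the arrangement in 19.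

**Further compounds**

F1 | step 8 | [4-(tert-butyldimethylsilyloxy)-3-methoxyphenyl]lithium | COc1cc([Li])ccc1O[Si](C)(C)C(C)(C)C
F2 | step 8 | (2S,3S)-1,4-bis[4-(tert-butyldimethylsilyloxy)-3-methoxyphenyl]-2,3-bis(hydroxymethyl)butane-1,4-dione | O=C(c1ccc(O[Si](C)(C)C(C)(C)C)c(OC)c1)[C@H](CO)[C@@H](CO)C(=O)c1ccc(O[Si](C)(C)C(C)(C)C)c(OC)c1
F3 | step 8 | (2S,3S)-1,4-bis[4-(tert-butyldimethylsilyloxy)-3-methoxyphenyl]-2,3-bis(hydroxymethyl)butane-1,4-diol (C1 and C4 undefined) | OC(c1ccc(O[Si](C)(C)C(C)(C)C)c(OC)c1)[C@H](CO)[C@@H](CO)C(O)c1ccc(O[Si](C)(C)C(C)(C)C)c(OC)c1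
F4 | step 3 | di-tert-butyl succinate | CC(C)(C)OC(=O)CCC(=O)OC(C)(C)C
F5 | step 3 | di-tert-butyl 2,3-bis(benzyloxymethyl)succinate (racemic C2 diastereomer plus meso) | CC(C)(C)OC(=O)C(COCc1ccccc1)C(COCc1ccccc1)C(=O)OC(C)(C)C
F6 | step 3 | 2,3-bis(benzyloxymethyl)succinic acid (racemic C2 diastereomer plus meso) | OC(=O)C(COCc1ccccc1)C(COCc1ccccc1)C(O)=O
F7 | step 3 | (2S,3S)-2,3-bis(benzyloxymethyl)succinic acid | OC(=O)[C@H](COCc1ccccc1)[C@@H](COCc1ccccc1)C(O)=O
F8 | step 9 | bis-TBS (2S,3S)-secoisolariciresinol | COc1cc(C[C@H](CO)[C@@H](CO)Cc2ccc(O[Si](C)(C)C(C)(C)C)c(OC)c2)ccc1O[Si](C)(C)C(C)(C)C
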